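At late times both earlier flasks stand still. From 3.00 h to 50.0 h, zeta holds left-handed product near 17.0%, and epsilon holds it near 53.5% from 4.00 h on, so I reckon end states. The asked 4.0 d is much longer than those first readings.

in all of them: left-handed substrate 0.34 M; right-handed substrate 0.34 M; free catalyst 0.68 mM; racemization catalyst 0.51 mM; impurity 0.17 mM
- zeta: coupling partner 0.19 M; run made earlier
- epsilon: coupling partner 1.2 M; run made earlier
- elm: coupling partner 0.250 M; time 4.0 d
- alder: coupling partner 0.500 M; time 4.0 d
- birch: coupling partner 1.00 M; time 4.0 d
- oak: coupling partner 2.00 M; time 4.0 d

| run | time / h | left-handed product / % | left-handed substrate / % |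
|---|---|---|---|
| zeta | 3.00 | 17 | 34 |
| zeta | 10.0 | 20 | 37 |
| zeta | 15.0 | 17 | 38 |
| zeta | 25.0 | 15 | 37 |
| zeta | 40.0 | 18 | 35 |
| zeta | 50.0 | 15 | 34 |
| epsilon | 4.00 | 53 | 3 |
| epsilon | 6.00 | 53 | 0 |
| epsilon | 10.0 | 50 | 1 |
| epsilon | 20.0 | 52 | 0 |
| epsilon | 30.0 | 57 | 0 |
| epsilon | 50.0 | 56 | 0 |

(scatter of a reading: 2 percentage points)

- free catalyst is single-handed; left-handed substrate and right-handed substrate are mirror images of each other, charged as a racemate, each of them at the stated concentration
- "hardly changes" means that all values lie within two and a half points (for a concentration: within two and a half percent of the largest)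

- [left-handed product] at the end for elm, alder, birch, oak, in this order
- the shape of the row from first to last (falls all the way / rises all the way / falls, then rises / rises, then falls / hardly changes)

I build the flask up one process at a time. First comes the coupling of partner with left-handed substrate on the free catalyst. Zeta stops with left-handed substrate still at 34%, so I take its partner, charged at 0.19 M, as the limiting reagent. It gave f = 0.608 of left-handed product per unit of partner.

Since f is less than one, I add a second coupling, which I suppose sends the remaining partner to right-handed product. Elm and alder, on my reckoning, then give 0.152 M and 0.304 M.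

Next comes racemization. In epsilon the partner is in excess and left-handed substrate reads 0%, yet the product stands above the 50.0% charged as left-handed substrate. That gain G, a reading with scatter 2 percentage points, is substrate carried over from the right-handed form while coupling lasted.

The partner does not stay nearly constant, though: full conversion of the substrate takes 0.680 M of it, against 1.2 M charged in epsilon. As a rough estimate of my own, I suppose that coupling lasts a time roughly inverse to the partner charge, so that fewer racemization half-lives fit inside it at a larger charge. I therefore carry the racemization allowance, W, the gain times the partner charge: 0.0420 M. It holds for these catalyst and impurity charges. For birch, W gives a gain of 4.20% and 0.369 M; for oak, 2.10% and 0.354 M. So my row climbs to birch, then drops.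

The forecast gives 0.152 M, 0.295 M, 0.364 M and 0.364 M, shape "rises all the way", holding that “the left-handed pool is capped at about 0.36 M”. My reckoning parts from it at oak, where its value stands above mine.

The flasks give 0.163 M, 0.310 M, 0.373 M and 0.353 M, shape "rises, then falls".

    racemization catalyst + impurity → spent catalyst (k = 4.80 × 10⁵ L mol⁻¹ h⁻¹)
    coupling partner + free catalyst + right-handed substrate → free catalyst + right-handed product (k = 1600 L² mol⁻² h⁻¹)
    left-handed substrate + racemization catalyst ⇌ right-handed substrate + racemization catalyst, rate k3*[racemization catalyst]*[left-handed substrate] forward; the back reaction follows from the equilibrium constant (k = 390 L mol⁻¹ h⁻¹)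
    coupling partner + free catalyst + left-handed substrate → free catalyst + left-handed product (k = 3400 L² mol⁻² h⁻¹)

At the end, right-handed product reads 48.1% in oak and 45.1% in birch. W divided by oak's partner charge gives a gain of 2.10%, and oak stands 1.9 points above 50.0%. Divided by birch's charge, W gives 4.20%, and birch stands 4.9 points above it.

(The runs stem from a simulated flask with made-up constants; noise was put on by code.)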